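All constants stand for no real mixture, and the outcome is calculated.

Two questions stand here, how the flask ends and how much side product it holds; I answer the first from the reagent's charge and half-life, and the second with one quantity, the reagent share.

    starting material + reagent → target (k1 = 0.011 M⁻¹ s⁻¹)
    second substrate + reagent → second product (k2 = 0.072 M⁻¹ s⁻¹)
    third substrate + reagent → third product (k3 = 0.0064 M⁻¹ s⁻¹)
    second substrate ⇌ dormant form (K4 = 0.48, k4 = 8.5 × 10⁻⁶ s⁻¹)
    starting material + target → side product (k5 = 0.023 M⁻¹ s⁻¹)

starting material 0.010 M; reagent 9.00 mM; second substrate 10.0 mM; third substrate 2.00 mM; time 8.0 d

- percentages count the starting material that a species holds: one side product counts as two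
- the reaction counts as stopped when no species that holds the starting material changes by six tenths of a point or more over the second half of the time
- run time (flask): 8.0 d

- the state of affairs at 8.0 d: stopped, and by what, or still going (forward and back rates have come level / the reagent has run out first / all of the starting material has reacted / it is still moving)
- the side product standing at 8.0 d, as a percentage of the starting material charged

I reckon by hand first. The reagent is the limiting reagent: 9.00 mM meets 22.0 mM of substrates, and its half-life at the charges is 0.228 h, so I expect the flask to stop for want of it. The half-life of target, 0.84 h, is far shorter than 8.0 d, so I let each target take a second starting material and become side product. At the start, the second substrate goes to second product 76 times as fast as to dormant form by the forward step, so I leave the dormant form out.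

What remains is the reagent share: the rate of the step from starting material to target over the summed rates of the reagent's steps. I take it at the charges, then put that answer back, holding each substrate at the mean of its charge and the end the first row implies.

| round | [starting material] | [second substrate] | [third substrate] | reagent share | side product |
|---|---|---|---|---|---|
| charges | 10 mM | 10.0 mM | 2.00 mM | 13.1% | 23.5% |
| means | 8.83 mM | 6.16 mM | 1.93 mM | 17.6% | 31.6% |

Reading down the columns, [second substrate] falls further than [starting material], so the share rises. I commit to the second row's reagent share and its 31.6%.

The forecast says the reagent has run out first and 34%: “the reaction stopped because reagent ran out”. Its figure is higher than mine.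

The simulation gives the reagent has run out first and 34.1%, with 0% of the reagent left at 8.00 d. Side product reads 34.1% at 0.800 d and 34.1% at 80.0 d. Read back, this flask's result is a reagent share of 18.9%, above my 17.6%. In the neighbour with 0.0040 M of starting material, the charges give a share of 5.66% and 25.5%. Means of 3.49 mM and 5.83 mM, with third substrate at its charge, give 8.15% and 36.7%. That neighbour computes to 42.6%.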